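**Strategy.** The pyranone ring C is cut at C2–C3 and at C4–C4a. The feature used is the C2–C3H2–C4(=O) chain of ring C, whose carbonyl sits on C4a of the phloroglucinol-type ring A, the only free position ortho to O1. In one operation a photochemical Wolff rearrangement moves the stereogenic carbon C2, with retention, from the future C4 to a diazo carbon that becomes C3, and the ketene so formed acylates C4a. The precursor is an acyclic (R)-α-aryloxy-α-aryl diazomethyl ketone that already holds O1, ring A with its prenyl group and ring B; its stereocentre comes from an asymmetric transfer hydrogenation followed by a Mitsunobu inversion.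

Key step: step 9

Remark on the chemistry: the target is the (2S)-flavanone. Carbonate 2 is taken as purchasable (otherwise one step from 2-methylbut-3-en-2-ol and di-tert-butyl dicarbonate). Diazomethane is generated from N-methyl-N-nitroso-p-toluenesulfonamide just before use.

**Step 1**
Reactants: 1 3,5-dimethoxyphenol; 2 tert-butyl 2-methylbut-3-en-2-yl carbonate
Product: 3 1,3-dimethoxy-5-[(2-methylbut-3-en-2-yl)oxy]benzene
Conditions: Pd(PPh3)4 (2 mol %), THF, 0 °C
Reagents that add atoms: none
Why: Decarboxylative Tsuji–Trost O-allylation: zerovalent palladium ionises the tertiary carbonate to a 1,1-dimethyl-π-allyl complex and tert-butoxide, and the phenoxide attacks the more substituted terminus under kinetic control to give the tertiary (reverse-prenyl) aryl ether.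

**Step 2**
Reactants: 3 1,3-dimethoxy-5-[(2-methylbut-3-en-2-yl)oxy]benzene
Product: 4 3,5-dimethoxy-2-(3-methylbut-2-en-1-yl)phenol
Conditions: Eu(fod)3 (10 mol %), CHCl3, 50 °C
Reagents that add atoms: none
Why: Aromatic Claisen rearrangement ([3,3]), accelerated by the oxophilic europium chelate, delivers the allyl terminus to either of the two equivalent ortho positions, and tautomerisation of the dienone leaves a normal prenyl group next to the hydroxyl.

**Step 3**
Reactants: 5 5-bromo-2-methoxyphenol
Product: 6 (5-bromo-2-methoxyphenoxy)(tert-butyl)dimethylsilane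
Conditions: TBSCl, imidazole, DMF, rt
Reagents that add atoms: tert-butyldimethylsilyl chloride (TBSCl), C[Si](C)(Cl)C(C)(C)C
Why: Standard silylation masks the ring B phenol, which would otherwise compete in the Mitsunobu step, be methylated by diazomethane and add to the ketene.

**Step 4**
Reactants: 6 (5-bromo-2-methoxyphenoxy)(tert-butyl)dimethylsilane; 7 diallyl oxalate
Product: 9 prop-2-en-1-yl 2-[3-(tert-butyldimethylsilyloxy)-4-methoxyphenyl]-2-oxoacetate, via aryllithium 8 (not isolated)
Conditions: n-BuLi, THF, −78 °C; then added to 7 (2.5 equiv), THF, −78 °C; aq NH4Cl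
Reagents that add atoms: none
Why: Bromine–lithium exchange followed by acylation with excess dialkyl oxalate should stop at the aryl glyoxylate, because the tetrahedral adduct persists at −78 °C and blocks a second addition.

**Step 5**
Reactants: 9 prop-2-en-1-yl 2-[3-(tert-butyldimethylsilyloxy)-4-methoxyphenyl]-2-oxoacetate
Product: 10 prop-2-en-1-yl (2S)-2-[3-(tert-butyldimethylsilyloxy)-4-methoxyphenyl]-2-hydroxyacetate
Conditions: RuCl(p-cymene)[(R,R)-TsDPEN] (1 mol %), HCO2H/Et3N (5:2), DMF, rt
Reagents that add atoms: none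
Why: Noyori–Ikariya asymmetric transfer hydrogenation of the activated α-keto ester; the (R,R) catalyst places the aryl group next to the η6-arene as it does for aryl alkyl ketones, which with an ester in place of the alkyl group corresponds to the (S) carbinol, and the allyl C=C is not reduced.

**Step 6**
Reactants: 10 prop-2-en-1-yl (2S)-2-[3-(tert-butyldimethylsilyloxy)-4-methoxyphenyl]-2-hydroxyacetate; 4 3,5-dimethoxy-2-(3-methylbut-2-en-1-yl)phenol
Product: 11 prop-2-en-1-yl (2R)-2-[3-(tert-butyldimethylsilyloxy)-4-methoxyphenyl]-2-[3,5-dimethoxy-2-(3-methylbut-2-en-1-yl)phenoxy]acetate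
Conditions: PPh3, DIAD, toluene, 0 °C to rt
Reagents that add atoms: none
Why: Mitsunobu etherification: the phenoxide displaces the alkoxyphosphonium group by SN2 with inversion, so the (S) carbinol becomes the (R) aryl ether that carries the O1–C2 bond; the adjacent ester disfavours ionisation at the benzylic carbon.

**Step 7**
Reactants: 11 prop-2-en-1-yl (2R)-2-[3-(tert-butyldimethylsilyloxy)-4-methoxyphenyl]-2-[3,5-dimethoxy-2-(3-methylbut-2-en-1-yl)phenoxy]acetate
Product: 12 (2R)-2-[3-(tert-butyldimethylsilyloxy)-4-methoxyphenyl]-2-[3,5-dimethoxy-2-(3-methylbut-2-en-1-yl)phenoxy]acetic acid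
Conditions: Pd(PPh3)4 (3 mol %), PhNHMe, THF, rt
Reagents that add atoms: none
Why: Tsuji–Trost deallylation frees the acid under near-neutral conditions; the weakly basic N-methylaniline traps the allyl group without epimerising the acidic α-CH or touching the aryl silyl ether.

**Step 8**
Reactants: 12 (2R)-2-[3-(tert-butyldimethylsilyloxy)-4-methoxyphenyl]-2-[3,5-dimethoxy-2-(3-methylbut-2-en-1-yl)phenoxy]acetic acid
Product: 14 (3R)-3-[3-(tert-butyldimethylsilyloxy)-4-methoxyphenyl]-1-diazo-3-[3,5-dimethoxy-2-(3-methylbut-2-en-1-yl)phenoxy]propan-2-one, via mixed carbonic anhydride 13 (not isolated)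
Conditions: i-BuOCOCl, N-methylmorpholine, THF, −20 °C; then CH2N2, Et2O, −20 to 0 °C
Reagents that add atoms: diazomethane, C=[N+]=[N-]
Why: Acylation of diazomethane by a mixed carbonic anhydride (first stage of the Arndt–Eistert sequence); the low temperature and the weak base should keep the α-stereocentre intact, and the prenyl alkene is inert to diazomethane.

**Step 9**
Reactants: 14 (3R)-3-[3-(tert-butyldimethylsilyloxy)-4-methoxyphenyl]-1-diazo-3-[3,5-dimethoxy-2-(3-methylbut-2-en-1-yl)phenoxy]propan-2-one
Product: 16 (2S)-2-[3-(tert-butyldimethylsilyloxy)-4-methoxyphenyl]-5,7-dimethoxy-8-(3-methylbut-2-en-1-yl)chroman-4-one, via ketene 15 (not isolated)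
Conditions: hν (blue LEDs, 450 nm), CH2Cl2 (0.01 M), −40 °C; then Sc(OTf)3 (10 mol %, in MeNO2), −40 to 0 °C
Reagents that add atoms: none
Why: Proposed new method: excitation of the diazoketone expels N2 with a concerted 1,2-shift of C2 from the carbonyl carbon to the diazo carbon (Wolff rearrangement), which makes the C2–C3 bond with retention at the migrating carbon; no new stereocentre is created, and the (R) centre of 14 becomes the (S) centre of 16 only because the ranking of its neighbours changes. The aldoketene 15 does not absorb at 450 nm and is then activated at oxygen by Sc(OTf)3, so that C4 is attacked by the ring A carbon ortho to O1 and to one methoxy group and para to the other; this closes ring C as a six-membered ring by intramolecular Friedel–Crafts acylation, and proton transfer from the Wheland intermediate to C3 gives the ketone and frees the catalyst. The closest known reactions are the Arndt–Eistert homologation, where the same kind of ketene is trapped by a heteroatom nucleophile, and the Lewis-acid-promoted Friedel–Crafts acylation of arenes by ketenes and by acylketenes released from Meldrum's acid derivatives, which gives chroman-4-ones; capture of a Wolff ketene by a tethered arene is the untested part. Regiochemistry on ring A is fixed because the other ortho position carries the prenyl group. The step needs arene acylation to win over indanone formation on ring B (five-membered closure onto a far less activated ring), over [2+2] addition to the prenyl alkene (medium-ring transition state) and over ketene dimerisation (suppressed by dilution), and the catalytic mild Lewis acid at low temperature is chosen so that the benzylic C2–O1 bond does not ionise.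

**Step 10**
Reactants: 16 (2S)-2-[3-(tert-butyldimethylsilyloxy)-4-methoxyphenyl]-5,7-dimethoxy-8-(3-methylbut-2-en-1-yl)chroman-4-one
Product: 17 (2S)-2-(3-hydroxy-4-methoxyphenyl)-5,7-dimethoxy-8-(3-methylbut-2-en-1-yl)chroman-4-one
Conditions: TBAF, AcOH (1:1), THF, 0 °C
Reagents that add atoms: none
Why: Fluoride cleaves the aryl Si–O bond, and the acetic acid buffer should prevent base-induced retro-oxa-Michael opening of ring C, which would racemise C2.

**Compound list**
1 | 3,5-dimethoxyphenol | COc1cc(O)cc(OC)c1 | starting material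
2 | tert-butyl 2-methylbut-3-en-2-yl carbonate | C=CC(C)(C)OC(=O)OC(C)(C)C | starting material
3 | 1,3-dimethoxy-5-[(2-methylbut-3-en-2-yl)oxy]benzene | COc1cc(OC)cc(OC(C)(C)C=C)c1 | intermediate
4 | 3,5-dimethoxy-2-(3-methylbut-2-en-1-yl)phenol | COc1cc(O)c(CC=C(C)C)c(OC)c1 | intermediate
5 | 5-bromo-2-methoxyphenol | COc1ccc(Br)cc1O | starting material
6 | (5-bromo-2-methoxyphenoxy)(tert-butyl)dimethylsilane | COc1ccc(Br)cc1O[Si](C)(C)C(C)(C)C | intermediate
7 | diallyl oxalate | C=CCOC(=O)C(=O)OCC=C | starting material
8 | [3-(tert-butyldimethylsilyloxy)-4-methoxyphenyl]lithium | [Li]c1ccc(OC)c(O[Si](C)(C)C(C)(C)C)c1 | intermediate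
9 | prop-2-en-1-yl 2-[3-(tert-butyldimethylsilyloxy)-4-methoxyphenyl]-2-oxoacetate | C=CCOC(=O)C(=O)c1ccc(OC)c(O[Si](C)(C)C(C)(C)C)c1 | intermediate
10 | prop-2-en-1-yl (2S)-2-[3-(tert-butyldimethylsilyloxy)-4-methoxyphenyl]-2-hydroxyacetate | C=CCOC(=O)[C@@H](O)c1ccc(OC)c(O[Si](C)(C)C(C)(C)C)c1 | intermediate
11 | prop-2-en-1-yl (2R)-2-[3-(tert-butyldimethylsilyloxy)-4-methoxyphenyl]-2-[3,5-dimethoxy-2-(3-methylbut-2-en-1-yl)phenoxy]acetate | C=CCOC(=O)[C@H](Oc1cc(OC)cc(OC)c1CC=C(C)C)c1ccc(OC)c(O[Si](C)(C)C(C)(C)C)c1 | intermediate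
12 | (2R)-2-[3-(tert-butyldimethylsilyloxy)-4-methoxyphenyl]-2-[3,5-dimethoxy-2-(3-methylbut-2-en-1-yl)phenoxy]acetic acid | OC(=O)[C@H](Oc1cc(OC)cc(OC)c1CC=C(C)C)c1ccc(OC)c(O[Si](C)(C)C(C)(C)C)c1 | intermediate
13 | mixed anhydride of 12 with isobutyl hydrogen carbonate, (2R) | CC(C)COC(=O)OC(=O)[C@H](Oc1cc(OC)cc(OC)c1CC=C(C)C)c1ccc(OC)c(O[Si](C)(C)C(C)(C)C)c1 | intermediate
14 | (3R)-3-[3-(tert-butyldimethylsilyloxy)-4-methoxyphenyl]-1-diazo-3-[3,5-dimethoxy-2-(3-methylbut-2-en-1-yl)phenoxy]propan-2-one | [N-]=[N+]=CC(=O)[C@H](Oc1cc(OC)cc(OC)c1CC=C(C)C)c1ccc(OC)c(O[Si](C)(C)C(C)(C)C)c1 | intermediate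
15 | (3S)-3-[3-(tert-butyldimethylsilyloxy)-4-methoxyphenyl]-3-[3,5-dimethoxy-2-(3-methylbut-2-en-1-yl)phenoxy]prop-1-en-1-one (ketene) | O=C=C[C@H](Oc1cc(OC)cc(OC)c1CC=C(C)C)c1ccc(OC)c(O[Si](C)(C)C(C)(C)C)c1 | intermediate
16 | (2S)-2-[3-(tert-butyldimethylsilyloxy)-4-methoxyphenyl]-5,7-dimethoxy-8-(3-methylbut-2-en-1-yl)chroman-4-one | COc1ccc([C@@H]2CC(=O)c3c(OC)cc(OC)c(CC=C(C)C)c3O2)cc1O[Si](C)(C)C(C)(C)C | intermediate
17 | (2S)-2-(3-hydroxy-4-methoxyphenyl)-5,7-dimethoxy-8-(3-methylbut-2-en-1-yl)chroman-4-one | COc1ccc([C@@H]2CC(=O)c3c(OC)cc(OC)c(CC=C(C)C)c3O2)cc1O | target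

**Step count**
Total: 10 steps. Longest linear sequence: 8 steps (5 to 17, steps 3 to 10).

**Steps most likely to fail**

1. Step 9 (bears the label "Proposed new method:"). The ketene may be consumed by dimerisation, or the Lewis acid may ionise the benzylic C2–O1 bond (loss of the phenol, erosion of configuration) faster than ring A is acylated. The fallback uses known chemistry and sets out from 14. Irradiation at 450 nm in THF/water at 0 °C traps the ketene with water as (3S)-3-[3-(tert-butyldimethylsilyloxy)-4-methoxyphenyl]-3-[3,5-dimethoxy-2-(3-methylbut-2-en-1-yl)phenoxy]propanoic acid F1 (Arndt–Eistert homologation, retention at the migrating carbon). Trifluoroacetic anhydride in CH2Cl2 at −20 to 0 °C then converts F1 into its mixed anhydride with trifluoroacetic acid F2, which acylates ring A intramolecularly (Friedel–Crafts) and comes back to the route at 16. The two bonds are then made in two separate operations.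

2. Step 6. The alkoxyphosphonium intermediate may ionise at the 4-methoxybenzylic carbon, which would give partial racemisation, or the ortho-substituted phenol may couple slowly. The fallback sets the stereocentre by catalysis instead and sets out from 6. Lithiation as in step 4 and addition to dimethyl oxalate give methyl 2-[3-(tert-butyldimethylsilyloxy)-4-methoxyphenyl]-2-oxoacetate F3. Condensation with p-toluenesulfonyl hydrazide gives the tosylhydrazone F4, and DBU in CH2Cl2 (Bamford–Stevens) gives methyl 2-[3-(tert-butyldimethylsilyloxy)-4-methoxyphenyl]-2-diazoacetate F5. Enantioselective O–H insertion of F5 into phenol 4, catalysed by PdCl2(PhCN)2 with a chiral spiro bis(oxazoline) ligand and Na[B(3,5-(CF3)2C6H3)4], the ligand enantiomer chosen to give the (R) product, gives methyl (2R)-2-[3-(tert-butyldimethylsilyloxy)-4-methoxyphenyl]-2-[3,5-dimethoxy-2-(3-methylbut-2-en-1-yl)phenoxy]acetate F6. Me3SnOH in 1,2-dichloroethane at 60 °C cleaves the methyl ester without epimerisation and comes back to the route at 12.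

3. Step 1. The very electron-rich phenol may be allylated on carbon by the π-allylpalladium intermediate, or the ether may equilibrate to the linear prenyl ether. The fallback builds the tertiary ether without a π-allyl intermediate and sets out from 1. Copper-catalysed propargylation with 3-chloro-3-methylbut-1-yne (CuCl2·2H2O cat., DBU, MeCN, 0 °C) gives 1,3-dimethoxy-5-[(2-methylbut-3-yn-2-yl)oxy]benzene F7. Semihydrogenation (H2, Pd/CaCO3 poisoned with Pb(OAc)2, quinoline, EtOAc) comes back to the route at 3.

**Further compounds**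
F1 | step 9 | (3S)-3-[3-(tert-butyldimethylsilyloxy)-4-methoxyphenyl]-3-[3,5-dimethoxy-2-(3-methylbut-2-en-1-yl)phenoxy]propanoic acid | OC(=O)C[C@H](Oc1cc(OC)cc(OC)c1CC=C(C)C)c1ccc(OC)c(O[Si](C)(C)C(C)(C)C)c1
F2 | step 9 | mixed anhydride of F1 with trifluoroacetic acid, (3S) | O=C(C[C@H](Oc1cc(OC)cc(OC)c1CC=C(C)C)c1ccc(OC)c(O[Si](C)(C)C(C)(C)C)c1)OC(=O)C(F)(F)F
F3 | step 6 | methyl 2-[3-(tert-butyldimethylsilyloxy)-4-methoxyphenyl]-2-oxoacetate | COC(=O)C(=O)c1ccc(OC)c(O[Si](C)(C)C(C)(C)C)c1
F4 | step 6 | methyl 2-[3-(tert-butyldimethylsilyloxy)-4-methoxyphenyl]-2-[2-(4-methylbenzenesulfonyl)hydrazinylidene]acetate | COC(=O)C(=NNS(=O)(=O)c1ccc(C)cc1)c1ccc(OC)c(O[Si](C)(C)C(C)(C)C)c1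
F5 | step 6 | methyl 2-[3-(tert-butyldimethylsilyloxy)-4-methoxyphenyl]-2-diazoacetate | COC(=O)C(=[N+]=[N-])c1ccc(OC)c(O[Si](C)(C)C(C)(C)C)c1
F6 | step 6 | methyl (2R)-2-[3-(tert-butyldimethylsilyloxy)-4-methoxyphenyl]-2-[3,5-dimethoxy-2-(3-methylbut-2-en-1-yl)phenoxy]acetate | COC(=O)[C@H](Oc1cc(OC)cc(OC)c1CC=C(C)C)c1ccc(OC)c(O[Si](C)(C)C(C)(C)C)c1
F7 | step 1 | 1,3-dimethoxy-5-[(2-methylbut-3-yn-2-yl)oxy]benzene | COc1cc(OC)cc(OC(C)(C)C#C)c1
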